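**Retrosynthetic overview**
- The two ester C6–O bonds are made last, by a double Mitsunobu esterification of (2E,6E)-2,6-dimethylocta-2,6-dienedioic acid (from geranyl acetate) with two molecules of 6-epi-incarvilline, with inversion at C6.
- 6-epi-Incarvilline comes from a bicyclic 4-methylidene ketone: hydride sets C6 and convex-face hydrogenation of the exocyclic alkene sets C4.
- The piperidine ring is disconnected at C1–C7a and N–C3: a (4R)-4-(3-chloroprop-1-en-2-yl)-2-methylcyclopent-2-enone and N-methyl-1-(trimethylsilyl)methanamine are joined in one flask by N-allylation and photoredox desilylative α-aminomethyl radical 6-exo conjugate cyclisation, a radical umpolung that unites two acceptor carbons.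
- Enabling feature: ring-fusion carbon C7a lies β to the oxygen-bearing C6 of the cyclopentane ring, so at the ketone level it is the β-carbon of a cyclopentenone; its partner C1 is the N–CH2 carbon of the N-methylpiperidine ring and can be made an α-amino radical; C3 is an allylic CH2 once the C4 methyl is held as an exocyclic methylene.
- Ring order: cyclopentenone first (from a (4R)-4-silyloxycyclopentenone by conjugate addition–elimination, α-methylation and allylic chlorination), piperidine ring second (key step).

Key step: step 5

Remark: N-methyl-1-(trimethylsilyl)methanamine is taken as a purchased reagent, and the C7 methyl group is assumed to equilibrate under base to the position trans to C1, as expected for a 2,3-disubstituted cyclopentanone.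

**Step 1**
Reactants: 1 (4R)-4-[(tert-butyldimethylsilyl)oxy]cyclopent-2-en-1-one; 2 isopropenylmagnesium bromide
Product: 4 (4R)-4-(prop-1-en-2-yl)cyclopent-2-en-1-one, via trans-silyloxy ketone 3 (not isolated)
Conditions: 2 (1.5 equiv), CuBr·SMe2 (10 mol %), THF, −78 °C; aq NH4Cl; then DBU, CH2Cl2, 0 °C
Reagents that add atoms: isopropenylmagnesium bromide (2), C=C(C)[Mg]Br
Why: Copper-catalysed conjugate addition of the Grignard reagent occurs anti to the silyloxy group, and E1cB β-elimination of silanolate from the resulting β-silyloxy ketone then moves the enone, so the C–O stereocentre is traded for the new C–C stereocentre (future C4a) in a conjugate addition–elimination sequence.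

**Step 2**
Reactants: 4 (4R)-4-(prop-1-en-2-yl)cyclopent-2-en-1-one
Product: 5 (4R)-2-iodo-4-(prop-1-en-2-yl)cyclopent-2-en-1-one
Conditions: I2, pyridine/CH2Cl2 (1:1), 0 °C to rt
Reagents that add atoms: iodine, II
Why: α-Iodination of the enone by the pyridine-mediated addition–iodination–elimination sequence (Baylis–Hillman-type) functionalises only the enone α-carbon and leaves the isolated alkene and the stereocentre untouched.

**Step 3**
Reactants: 5 (4R)-2-iodo-4-(prop-1-en-2-yl)cyclopent-2-en-1-one
Product: 6 (4R)-2-methyl-4-(prop-1-en-2-yl)cyclopent-2-en-1-one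
Conditions: MeZnCl (1.5 equiv), Pd(PPh3)4 (5 mol %), THF, rt
Reagents that add atoms: methylzinc chloride, C[Zn]Cl
Why: Negishi cross-coupling of the α-iodoenone with methylzinc chloride runs under neutral conditions at room temperature, so the doubly allylic stereocentre is not exposed to base.

**Step 4**
Reactants: 6 (4R)-2-methyl-4-(prop-1-en-2-yl)cyclopent-2-en-1-one
Product: 7 (4R)-4-(3-chloroprop-1-en-2-yl)-2-methylcyclopent-2-en-1-one
Conditions: Ca(OCl)2, solid CO2, CH2Cl2/H2O, 0 °C
Reagents that add atoms: calcium hypochlorite, [Ca+2].[O-]Cl.[O-]Cl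
Why: Hypochlorous acid generated in situ effects an ene-type allylic chlorination of the electron-rich 1,1-disubstituted alkene (chlorine to the terminal carbon, loss of a methyl proton, double-bond shift), a reaction type well established for isopropenyl groups of terpenoid enones, while the electron-poor enone alkene is inert.

**Step 5**
Reactants: 7 (4R)-4-(3-chloroprop-1-en-2-yl)-2-methylcyclopent-2-en-1-one; 8 N-methyl-1-(trimethylsilyl)methanamine
Product: 10 (4aR,7S,7aR)-2,7-dimethyl-4-methylideneoctahydro-6H-cyclopenta[c]pyridin-6-one, via tertiary α-silylamine 9 (not isolated)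
Conditions: 8 (1.2 equiv), NaHCO3, MeCN, 40 °C, dark; then [Ir(dF(CF3)ppy)2(dtbbpy)]PF6 (1 mol %), MeOH, blue LEDs (450 nm), rt, degassed; then K2CO3, MeOH, rt
Reagents that add atoms: N-methyl-1-(trimethylsilyl)methanamine (8), CNC[Si](C)(C)C
Why: In the dark the secondary amine displaces the allylic chloride (SN2, N–C3); on irradiation the excited iridium photocatalyst oxidises the resulting tertiary α-silylamine to its aminium radical cation, which loses the silyl group to methanol and gives the nucleophilic α-aminomethyl radical at C1, and this radical adds to C7a, the β-carbon of the cyclopentenone, after which the α-keto radical at C7 is reduced by the reduced photocatalyst to the enolate and protonated, so the sequence is redox-neutral and joins two carbons (C1 and C7a) that are both acceptors in polar terms. The closest known reaction type is the photoinduced-electron-transfer (photoredox) conjugate addition and cyclisation of α-silylamines onto enones, a Giese-type radical addition. The piperidine ring closes in the 6-exo-trig mode, the N–C1 unit being annulated onto the C3–C4–C4a–C7a chain in a formal (4+2) sense. C7a is controlled by the existing C4a centre, because the tether that hangs from C4a can reach only the same face of the planar enone and a cis ring fusion must result; C7 is set under thermodynamic control by the closing K2CO3/MeOH equilibration, which should place the methyl group trans to C1. The step needs C–Si rather than C–H fragmentation of the aminium ion (secured by the silyl group and methanol), 6-exo attack at C7a rather than 7-endo attack at C7 (secured by the polarity match and the stabilised α-keto radical), and an amine without N–H so that no aza-Michael closure competes (secured because the N-methyl secondary amine becomes tertiary on allylation).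

**Step 6**
Reactants: 10 (4aR,7S,7aR)-2,7-dimethyl-4-methylideneoctahydro-6H-cyclopenta[c]pyridin-6-one
Product: 11 (4R,4aS,7S,7aR)-2,4,7-trimethyloctahydro-6H-cyclopenta[c]pyridin-6-one
Conditions: H2 (1 atm), RhCl(PPh3)3 (5 mol %), toluene/EtOH, rt
Reagents that add atoms: none
Why: Homogeneous hydrogenation with RhCl(PPh3)3 should reduce only the unhindered 1,1-disubstituted alkene without allylic C–N hydrogenolysis or ketone reduction, and hydrogen should be delivered to the face of C4 that carries H4a (anti to the cyclopentanone ring), which makes H4 cis to H4a and gives the 4R centre.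

**Step 7**
Reactants: 11 (4R,4aS,7S,7aR)-2,4,7-trimethyloctahydro-6H-cyclopenta[c]pyridin-6-one
Product: 12 6-epi-incarvilline, (4R,4aS,6S,7S,7aR)-2,4,7-trimethyloctahydro-1H-cyclopenta[c]pyridin-6-ol
Conditions: NaBH4, MeOH, −20 to 0 °C
Reagents that add atoms: none
Why: Borohydride reduction of the cyclopentanone is expected to deliver hydride from the convex face, anti to the piperidine ring, giving the 6S alcohol with the hydroxyl trans to the C7 methyl group, the usual outcome for small hydrides with 2-methylcyclopentanones.

**Step 8**
Reactants: 13 geranyl acetate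
Product: 14 (2E,6E)-8-hydroxy-3,7-dimethylocta-2,6-dien-1-yl acetate
Conditions: SeO2 (10 mol %), t-BuOOH, salicylic acid (10 mol %), CH2Cl2, rt
Reagents that add atoms: selenium dioxide, O=[Se]=O (catalytic oxygen carrier); tert-butyl hydroperoxide, CC(C)(C)OO (terminal oxidant)
Why: Catalytic SeO2/tert-butyl hydroperoxide allylic oxidation (ene reaction, then [2,3]-sigmatropic shift) should hydroxylate selectively the (E)-methyl group of the electron-rich terminal alkene, the 2,3-alkene being deactivated by the allylic acetate, and so fixes the 6E geometry.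

**Step 9**
Reactants: 14 (2E,6E)-8-hydroxy-3,7-dimethylocta-2,6-dien-1-yl acetate
Product: 15 (2E,6E)-2,6-dimethylocta-2,6-diene-1,8-diol
Conditions: K2CO3 (20 mol %), MeOH, rt
Reagents that add atoms: none
Why: Base-catalysed transesterification with methanol removes the acetate without touching the alkene geometry.

**Step 10**
Reactants: 15 (2E,6E)-2,6-dimethylocta-2,6-diene-1,8-diol
Product: 17 (2E,6E)-2,6-dimethylocta-2,6-dienedioic acid, via dienedial 16 (not isolated)
Conditions: MnO2, CH2Cl2, rt, filter; then NaClO2, NaH2PO4, 2-methylbut-2-ene, t-BuOH/H2O, 0 °C to rt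
Reagents that add atoms: sodium chlorite, [Na+].[O-]Cl=O
Why: MnO2 oxidises both allylic alcohols to the conjugated dialdehyde and the Pinnick oxidation (chlorite with a hypochlorite scavenger) then converts both aldehydes to acids without isomerising the E alkenes.

**Step 11**
Reactants: 12 6-epi-incarvilline (2.2 equiv); 17 (2E,6E)-2,6-dimethylocta-2,6-dienedioic acid
Product: 18 bis[(4R,4aS,6R,7S,7aR)-2,4,7-trimethyloctahydro-1H-cyclopenta[c]pyridin-6-yl] (2E,6E)-2,6-dimethylocta-2,6-dienedioate
Conditions: PPh3, DIAD, THF, 0 °C to rt
Reagents that add atoms: none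
Why: In this double Mitsunobu esterification each alkoxyphosphonium ion derived from 12 should be displaced by a carboxylate of 17 in an SN2 reaction from the convex face with inversion at C6 (6S to 6R), which brings both oxygen-bearing centres to the target configuration; the tertiary amines are tolerated.

**Compound list**
1 | (4R)-4-[(tert-butyldimethylsilyl)oxy]cyclopent-2-en-1-one | O=C1C[C@@H](O[Si](C)(C)C(C)(C)C)C=C1 | starting material
2 | isopropenylmagnesium bromide | C=C(C)[Mg]Br | starting material
3 | (3R,4S)-3-[(tert-butyldimethylsilyl)oxy]-4-(prop-1-en-2-yl)cyclopentan-1-one (trans) | O=C1C[C@@H](O[Si](C)(C)C(C)(C)C)[C@H](C(C)=C)C1 | intermediate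
4 | (4R)-4-(prop-1-en-2-yl)cyclopent-2-en-1-one | O=C1C[C@@H](C(C)=C)C=C1 | intermediate
5 | (4R)-2-iodo-4-(prop-1-en-2-yl)cyclopent-2-en-1-one | O=C1C[C@@H](C(C)=C)C=C1I | intermediate
6 | (4R)-2-methyl-4-(prop-1-en-2-yl)cyclopent-2-en-1-one | O=C1C[C@@H](C(C)=C)C=C1C | intermediate
7 | (4R)-4-(3-chloroprop-1-en-2-yl)-2-methylcyclopent-2-en-1-one | O=C1C[C@@H](C(=C)CCl)C=C1C | intermediate
8 | N-methyl-1-(trimethylsilyl)methanamine | CNC[Si](C)(C)C | starting material
9 | (4R)-2-methyl-4-(3-{methyl[(trimethylsilyl)methyl]amino}prop-1-en-2-yl)cyclopent-2-en-1-one | O=C1C[C@@H](C(=C)CN(C)C[Si](C)(C)C)C=C1C | intermediate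
10 | (4aR,7S,7aR)-2,7-dimethyl-4-methylideneoctahydro-6H-cyclopenta[c]pyridin-6-one | O=C1C[C@@H]2[C@@H](CN(C)CC2=C)[C@@H]1C | intermediate
11 | (4R,4aS,7S,7aR)-2,4,7-trimethyloctahydro-6H-cyclopenta[c]pyridin-6-one | O=C1C[C@@H]2[C@@H](CN(C)C[C@@H]2C)[C@@H]1C | intermediate
12 | 6-epi-incarvilline, (4R,4aS,6S,7S,7aR)-2,4,7-trimethyloctahydro-1H-cyclopenta[c]pyridin-6-ol | O[C@H]1C[C@@H]2[C@@H](CN(C)C[C@@H]2C)[C@@H]1C | intermediate
13 | geranyl acetate, (2E)-3,7-dimethylocta-2,6-dien-1-yl acetate | CC(C)=CCC/C(C)=C/COC(C)=O | starting material
14 | (2E,6E)-8-hydroxy-3,7-dimethylocta-2,6-dien-1-yl acetate | OC/C(C)=C/CC/C(C)=C/COC(C)=O | intermediate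
15 | (2E,6E)-2,6-dimethylocta-2,6-diene-1,8-diol | OC/C(C)=C/CC/C(C)=C/CO | intermediate
16 | (2E,6E)-2,6-dimethylocta-2,6-dienedial | O=C/C(C)=C/CC/C(C)=C/C=O | intermediate
17 | (2E,6E)-2,6-dimethylocta-2,6-dienedioic acid | OC(=O)/C(C)=C/CC/C(C)=C/C(=O)O | intermediate
18 | bis[(4R,4aS,6R,7S,7aR)-2,4,7-trimethyloctahydro-1H-cyclopenta[c]pyridin-6-yl] (2E,6E)-2,6-dimethylocta-2,6-dienedioate | C/C(=C\C(=O)O[C@@H]1C[C@@H]2[C@@H](CN(C)C[C@@H]2C)[C@@H]1C)CC/C=C(\C)C(=O)O[C@@H]1C[C@@H]2[C@@H](CN(C)C[C@@H]2C)[C@@H]1C | target

**Step count and risks**
Total steps: 11. Longest linear sequence: 8 (steps 1 to 7, then step 11); steps 8 to 10 form the diacid branch.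

Steps most likely to fail:

Step 5. The aminium radical cation may lose an α-proton instead of silicon, the radical may be quenched before it cyclises, or the secondary amine may be oxidised before it has been allylated. The fallback sets out from 7 and separates the two bond formations, replacing the silicon trigger by a carboxylate trigger. Alkylation of sarcosine tert-butyl ester with 7 (NaHCO3, MeCN) should give the tert-butyl amino ester F1. TFA in CH2Cl2 should cleave it to the N,N-dialkylglycine F2. A photoredox decarboxylative radical conjugate addition ([Ir(dF(CF3)ppy)2(dtbbpy)]PF6, K2HPO4, DMF, blue LEDs) should then generate the same α-aminomethyl radical by loss of CO2; 6-exo cyclisation and K2CO3/MeOH equilibration bring the route back at 10.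

Step 4. Proton loss may occur from the doubly allylic ring methine instead of the methyl group (giving a conjugated alkylidene and loss of the stereocentre), or chlorohydrin may form. The fallback sets out from 6 and installs oxygen first. SeO2 (cat.)/t-BuOOH allylic hydroxylation, which prefers a methyl over a methine position, should give the allylic alcohol F3. An Appel chlorination (PPh3, CCl4, CH2Cl2) converts it to the chloride, and the route is rejoined at 7.

Step 11. The activated, hindered secondary alcohol may eliminate, or the reaction may stall at the mono-ester. The fallback sets out from 12 and separates inversion from ester formation. Mitsunobu inversion with 4-nitrobenzoic acid (PPh3, DIAD, THF), a more acidic pronucleophile, should give the inverted 4-nitrobenzoate F4. Methanolysis (K2CO3, MeOH) should give incarvilline F5 with the 6R configuration. Steglich esterification of F5 (2.2 equiv) with 17 (EDC·HCl, DMAP, CH2Cl2) then forms both esters with retention and the route is rejoined at 18.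

**Further compounds**
F1 | step 5 | tert-butyl N-methyl-N-{2-[(1R)-3-methyl-4-oxocyclopent-2-en-1-yl]prop-2-en-1-yl}glycinate | O=C1C[C@@H](C(=C)CN(C)CC(=O)OC(C)(C)C)C=C1C
F2 | step 5 | N-methyl-N-{2-[(1R)-3-methyl-4-oxocyclopent-2-en-1-yl]prop-2-en-1-yl}glycine | O=C1C[C@@H](C(=C)CN(C)CC(=O)O)C=C1C
F3 | step 4 | (4R)-4-(3-hydroxyprop-1-en-2-yl)-2-methylcyclopent-2-en-1-one | O=C1C[C@@H](C(=C)CO)C=C1C
F4 | step 11 | (4R,4aS,6R,7S,7aR)-2,4,7-trimethyloctahydro-1H-cyclopenta[c]pyridin-6-yl 4-nitrobenzoate | O=C(O[C@@H]1C[C@@H]2[C@@H](CN(C)C[C@@H]2C)[C@@H]1C)c1ccc(cc1)[N+](=O)[O-]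
F5 | step 11 | incarvilline, (4R,4aS,6R,7S,7aR)-2,4,7-trimethyloctahydro-1H-cyclopenta[c]pyridin-6-ol | O[C@@H]1C[C@@H]2[C@@H](CN(C)C[C@@H]2C)[C@@H]1C
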